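Readings and results were computed on assumed constants.

Without fitting a rate constant, a ledger of Monday's run gives a reckoning of where this flask ends, with each reading entered as a share of the charge.

- Monday's: substrate 0.093 M (fed, over 15 s); gas 14 mM (held); run made earlier
- flask: substrate 0.062 M (fed, over 15 s); gas 14 mM (held); time 80 min

Monday's run (percent of the substrate charged)

| time / min | substrate / % | product / % |
|---|---|---|
| 1.33 | 52 | 22 |
| 2.50 | 33 | 50 |
| 5.00 | 14 | 79 |
| 8.00 | 7 | 87 |
| 15.0 | 6 | 92 |

(scatter of a reading: 2 percentage points)

- the numbers in the tables scatter with a standard deviation of 2 percentage points
- at the start none of the gas is in solution
- the reaction counts as stopped when no species that holds the substrate changes by six tenths of a point or more over the second half of the time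

* the state of affairs at 80 min: stopped, and by what, or still going (forward and back rates have come level / it is still moving / all of the substrate has reacted)
* conversion of substrate at 80 min
* amount of product at 80 min, in percent of the substrate charged

Monday's substrate and product do not add up to the charge, so the ledger needs a third entry, the gap:

gap at 1.33 min: 26.0%
gap at 5.00 min: 7.00%
gap at 15.0 min: 2.00%

Some of the charge therefore sits in an unseen form on its way to product.

A first round of the reckoning uses the last readings and ignores the gap:

product/substrate = 15.3, so substrate = 6.13% and product = 93.9%

A second round puts the gap back. Substrate changes little over the last two readings, so their mean is 6.50%, and this is the rest share, the part of the charge left as free substrate at equilibrium. The same mean for product gives 89.5%, which leaves a gap of 4.00%, with a scatter of about 2 percentage points.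

Above the rest share, Monday's substrate excess halves in

1.37 min

The flask's 80 min is far longer than that Monday half-time, so, taking the flask to run at a like pace, this reckoning has it at rest. With gas held at the same level, and on the assumption that substrate goes one for one to product, its charge of 0.062 M leaves the shares unchanged: conversion 93.5%, product 89.5%.

The forecast, reading “The flat tail, while product stays high, looks like a reversible stop”, gives forward and back rates have come level, conversion 94% (91.5% to 97%) and product 93% (89.5% to 96%), higher on product than this second round.

The flask gives forward and back rates have come level, conversion 94.5% and product 88.9%.

    adduct ⇌ product (K = 15.7, k = 0.0186 s⁻¹)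
    substrate + coupling partner ⇌ adduct (K = 74.0 M⁻¹, k = 9.21 M⁻¹ s⁻¹)
    gas ⇌ coupling partner, rate k3*(csat - [coupling partner]) (kL = 0.0615 s⁻¹)

The rest share stays a reading, 6.50% with the scatter of Monday's readings; the flask holds 5.46% of free substrate at 80.0 min, and its adduct stands at 5.66%. The flask has come to rest: at 40.0 min it already holds 5.46% of substrate and 88.9% of product, and at 800 min it holds 5.46% and 88.9%. Ten times the time gives conversion 94.5% and product 88.9%, so the later reading leaves conversion where it was.

For a neighbouring flask, the same in all but its charge of c_substrate = 0.025 M, the rest share again gives conversion 93.5% and product 89.5%. Computed, that neighbour gives 94.5% and 88.9%, with 5.5% of its substrate left unbound.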